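**Strategy**

The route rests on cutting C4–C5 and C1'–C2'. C4 and C2' carry methyl groups of the same spatial sense on either side of C6 (chain C4–C5–C6–C1'–C2'), so when C6 of the later 1,2-dioxane ring (O1–O2–C3–C4–C5–C6) is an sp2 carbon with an exocyclic CH2, the C3–C3' backbone is C2-symmetric. One double Evans alkylation of a bis-allylic diiodide by two identical imide enolates then makes both bonds and both methyl stereocentres in a single operation. The precursors are (R)-4-benzyl-3-propanoyloxazolidin-2-one (two equivalents) and 3-iodo-2-(iodomethyl)prop-1-ene. Afterwards the homotopic ends are differentiated, the CH2 becomes the C6 methyl on peroxidation, and an oxa-Michael closure builds the ring.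

Key step: step 3

Remark: the (2S,6S) centres of the bis-imide become C4 (S) and C2' (R) of the target, the letter at C2' changing only through the CIP ranking. C6 is formed without facial control, because the two arms are nearly equivalent, and the 6R epimer is secured by separation after ring closure (step 13).

**Route**

Step 1
Reactants: 1 (R)-4-benzyl-1,3-oxazolidin-2-one; 2 propanoyl chloride
Product: 4 (R)-4-benzyl-3-propanoyl-1,3-oxazolidin-2-one, via N-lithio oxazolidinone 3 (not isolated)
Conditions: n-BuLi, THF, −78 °C; then 2, −78 → 0 °C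
Reagents that add atoms: none
Why: N-Acylation of the lithiated oxazolidinone with an acid chloride is the standard preparation of Evans imides and leaves the benzyl-bearing stereocentre untouched.

Step 2
Reactants: 5 3-chloro-2-(chloromethyl)prop-1-ene
Product: 6 3-iodo-2-(iodomethyl)prop-1-ene
Conditions: NaI (4 equiv), acetone, rt, dark
Reagents that add atoms: sodium iodide, [Na+].[I-]
Why: Finkelstein exchange at the two allylic CH2Cl groups is driven by precipitation of NaCl from acetone and should give the more reactive diiodide, which is used fresh.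

Step 3
Reactants: 4 (R)-4-benzyl-3-propanoyl-1,3-oxazolidin-2-one (2.3 equiv); 6 3-iodo-2-(iodomethyl)prop-1-ene (1.0 equiv)
Product: 9 (4R,4'R)-3,3'-[(2S,6S)-2,6-dimethyl-4-methylideneheptanedioyl]bis(4-benzyl-1,3-oxazolidin-2-one), via sodium Z-enolate 7 (not isolated), via mono-alkylated allylic iodide 8 (not isolated)
Conditions: NaN(SiMe3)2 (2.3 equiv), THF, −78 °C; then 6, −78 → −40 °C
Reagents that add atoms: none
Why: NaN(SiMe3)2 converts imide 4 into the sodium-chelated Z-enolate 7, which displaces iodide from one allylic CH2I of 6 by SN2, and the mono-alkylated allylic iodide 8 is alkylated again in the same way, so that C4–C5 and C1'–C2' are both formed. The closest known reaction is the Evans asymmetric alkylation of an oxazolidinone imide enolate with an allylic halide, here run in two directions on one bis-electrophile. No ring is closed. Both new stereocentres (C4 and C2') are set by the auxiliary: the benzyl group on the oxazolidinone blocks one face of the rigid chelate, the electrophile enters from the other face, and each centre should come out S in the bis-imide. The step needs the same enolate face twice and complete double substitution; the first is secured by the chelated Z-enolate, the second by the two equally reactive, unhindered allylic C–I bonds and the excess of enolate. A single facial error ends in the unsymmetrical diastereomer, which chromatography should remove, so the C2-symmetric product should be of very high enantiomeric purity.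

Step 4
Reactants: 9 (4R,4'R)-3,3'-[(2S,6S)-2,6-dimethyl-4-methylideneheptanedioyl]bis(4-benzyl-1,3-oxazolidin-2-one)
Product: 11 (2S,6S)-2,6-dimethyl-4-methylideneheptane-1,7-diol, via hydroxy imide 10 (not isolated)
Conditions: LiBH4 (4 equiv), MeOH (4 equiv), THF, 0 °C → rt
Reagents that add atoms: none
Why: Reductive cleavage of the Evans auxiliary: borohydride attacks the exocyclic imide carbonyl at each end, so both acyl groups should be reduced to primary alcohols with C4 and C2' untouched and the auxiliary released for reuse.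

Step 5
Reactants: 11 (2S,6S)-2,6-dimethyl-4-methylideneheptane-1,7-diol
Product: 13 (2S,6S)-7-{[tert-butyl(dimethyl)silyl]oxy}-2,6-dimethyl-4-methylideneheptan-1-ol, via monosodium alkoxide 12 (not isolated)
Conditions: NaH (1.0 equiv), THF, rt; then TBSCl (1.0 equiv), rt
Reagents that add atoms: tert-butyldimethylsilyl chloride, CC(C)(C)[Si](C)(C)Cl
Why: Williamson-type O-silylation of the monosodium alkoxide of a symmetric diol; the two hydroxyl groups are homotopic, so either gives the same compound and only double silylation has to be limited by the single equivalent of base and chloride.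

Step 6
Reactants: 13 (2S,6S)-7-{[tert-butyl(dimethyl)silyl]oxy}-2,6-dimethyl-4-methylideneheptan-1-ol
Product: 14 tert-butyl{[(2S,6S)-7-iodo-2,6-dimethyl-4-methylideneheptyl]oxy}dimethylsilane
Conditions: I2, PPh3, imidazole, CH2Cl2, 0 °C → rt
Reagents that add atoms: iodine, II
Why: Appel-type iodination replaces the primary hydroxyl by iodide through SN2 attack at CH2, which cannot affect the neighbouring stereocentre, and the imidazole-buffered medium spares the silyl ether.

Step 7
Reactants: 14 tert-butyl{[(2S,6S)-7-iodo-2,6-dimethyl-4-methylideneheptyl]oxy}dimethylsilane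
Product: 15 tert-butyl{[(2S,6S)-2,6-dimethyl-4-methylidenenon-8-yn-1-yl]oxy}dimethylsilane
Conditions: HC≡CLi·H2NCH2CH2NH2 (2 equiv), DMSO, 10 °C → rt
Reagents that add atoms: lithium acetylide (ethylenediamine complex), [Li+].[C-]#C
Why: SN2 alkylation of lithium acetylide by the primary iodide in DMSO should add C4' and C5' as a terminal alkyne; the single β-branch slows substitution, but elimination is not expected to dominate with this small nucleophile.

Step 8
Reactants: 15 tert-butyl{[(2S,6S)-2,6-dimethyl-4-methylidenenon-8-yn-1-yl]oxy}dimethylsilane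
Product: 17 tert-butyl{[(2S,6S,8E)-9-iodo-2,6,8-trimethyl-4-methylidenenon-8-en-1-yl]oxy}dimethylsilane, via alkenylalane 16 (not isolated)
Conditions: AlMe3 (3 equiv), Cp2ZrCl2 (0.25 equiv), CH2Cl2, 0 °C → rt; then I2, THF, −30 → 0 °C
Reagents that add atoms: trimethylaluminium, C[Al](C)C; iodine, II
Why: Negishi zirconium-catalysed carboalumination adds CH3 and Al syn across the terminal alkyne with the methyl on the internal carbon, and iodinolysis of the C–Al bond with retention should give the E-iodoalkene, the 1,1-disubstituted alkene being inert to carbometalation under these conditions.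

Step 9
Reactants: 17 tert-butyl{[(2S,6S,8E)-9-iodo-2,6,8-trimethyl-4-methylidenenon-8-en-1-yl]oxy}dimethylsilane
Product: 18 (2S,6S,8E)-9-iodo-2,6,8-trimethyl-4-methylidenenon-8-en-1-ol
Conditions: camphorsulfonic acid (0.1 equiv), MeOH/CH2Cl2, 0 °C → rt
Reagents that add atoms: none
Why: Acid-catalysed methanolysis transfers the silyl group of the primary silyl ether to methanol and should leave the iodoalkene and the methylidene group unchanged.

Step 10
Reactants: 18 (2S,6S,8E)-9-iodo-2,6,8-trimethyl-4-methylidenenon-8-en-1-ol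
Product: 19 (2S,6S,8E)-9-iodo-2,6,8-trimethyl-4-methylidenenon-8-enal
Conditions: Dess–Martin periodinane, CH2Cl2, 0 °C → rt
Reagents that add atoms: none
Why: Dess–Martin oxidation converts the primary alcohol into the aldehyde under mild, non-basic conditions so that the α-stereocentre C4 should not epimerise; the aldehyde is used directly.

Step 11
Reactants: 19 (2S,6S,8E)-9-iodo-2,6,8-trimethyl-4-methylidenenon-8-enal
Product: 20 methyl (2E,4S,8S,10E)-11-iodo-4,8,10-trimethyl-6-methylideneundeca-2,10-dienoate
Conditions: Ph3P=CHCO2Me, CH2Cl2, rt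
Reagents that add atoms: methyl (triphenylphosphoranylidene)acetate, COC(=O)C=P(c1ccccc1)(c1ccccc1)c1ccccc1
Why: Wittig olefination with a stabilised ylide should give the E-enoate (C2=C3) selectively and is mild enough to keep the configuration at C4.

Step 12
Reactants: 20 methyl (2E,4S,8S,10E)-11-iodo-4,8,10-trimethyl-6-methylideneundeca-2,10-dienoate
Product: 21 methyl (2E,4S,8R,10E)-11-iodo-4,6,8,10-tetramethyl-6-[(triethylsilyl)peroxy]undeca-2,10-dienoate as the pair of C6 epimers
Conditions: Co(thd)2 [cobalt bis(2,2,6,6-tetramethylheptane-3,5-dionate), 10 mol %], O2 (1 atm), Et3SiH (2 equiv), ClCH2CH2Cl, rt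
Reagents that add atoms: dioxygen, O=O; triethylsilane, CC[SiH](CC)CC
Why: Mukaiyama–Isayama hydroperoxysilylation: the cobalt hydride should transfer a hydrogen atom to the terminal CH2 of the electron-rich 1,1-disubstituted alkene faster than to the enoate or the iodoalkene, the tertiary C6 radical is trapped by O2 and the peroxide is silylated, so the CH2 becomes the C6 methyl; the two faces of the C6 radical are nearly equivalent, so both C6 epimers are expected.

Step 13
Reactants: 21 methyl (2E,4S,8R,10E)-11-iodo-4,6,8,10-tetramethyl-6-[(triethylsilyl)peroxy]undeca-2,10-dienoate (C6 epimers)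
Product: 23 methyl 2-[(3R,4S,6R)-6-[(2R,4E)-5-iodo-2,4-dimethylpent-4-en-1-yl]-4,6-dimethyl-1,2-dioxan-3-yl]acetate, via C6 hydroperoxide 22 (not isolated)
Conditions: HCl (cat.), MeOH, 0 °C; then Et2NH (0.2 equiv), CF3CH2OH, rt; chromatographic separation of the C6 epimers
Reagents that add atoms: none
Why: Acidic methanolysis frees the hydroperoxide, which should close by amine-catalysed, reversible intramolecular oxa-Michael addition (6-exo-trig) to the E-enoate through a chair with the C4 methyl and the ester-bearing arm equatorial, setting C3 trans to C4 (3R); the two ring diastereomers that differ at C6 are separated and the 6R isomer (side chain equatorial, C6 methyl axial) is carried on.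

Step 14
Reactants: 24 allylbenzene (2 equiv); 25 4,4,5,5-tetramethyl-2-(prop-1-en-2-yl)-1,3,2-dioxaborolane
Product: 26 4,4,5,5-tetramethyl-2-[(2Z)-4-phenylbut-2-en-2-yl]-1,3,2-dioxaborolane (boron trans to the benzyl group)
Conditions: second-generation Grubbs catalyst (5 mol %), CH2Cl2, 40 °C
Reagents that add atoms: none
Why: Ruthenium-catalysed olefin cross-metathesis of a terminal alkene with a 1,1-disubstituted alkenyl boronate should give the trisubstituted alkenyl boronate with boron trans to the benzyl-bearing carbon, as with methacrylate-type partners, because the planar boronate avoids the cis alkyl group.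

Step 15
Reactants: 23 methyl 2-[(3R,4S,6R)-6-[(2R,4E)-5-iodo-2,4-dimethylpent-4-en-1-yl]-4,6-dimethyl-1,2-dioxan-3-yl]acetate; 26 4,4,5,5-tetramethyl-2-[(2Z)-4-phenylbut-2-en-2-yl]-1,3,2-dioxaborolane (1.5 equiv)
Product: 27 methyl 2-[(3R,4S,6R)-4,6-dimethyl-6-[(2R,4E,6E)-2,4,6-trimethyl-8-phenylocta-4,6-dien-1-yl]-1,2-dioxan-3-yl]acetate
Conditions: Pd(dppf)Cl2 (5 mol %), K3PO4 (3 equiv, aq.), THF, 40 °C, degassed
Reagents that add atoms: none
Why: Suzuki–Miyaura coupling of an alkenyl iodide with an alkenyl boronate proceeds with retention of both alkene geometries and should form C5'–C6' of the E,E-diene, and mild aqueous phosphate with the zerovalent palladium catalyst generated from Pd(dppf)Cl2 is expected to spare the dialkyl peroxide and the ester.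

Step 16
Reactants: 27 methyl 2-[(3R,4S,6R)-4,6-dimethyl-6-[(2R,4E,6E)-2,4,6-trimethyl-8-phenylocta-4,6-dien-1-yl]-1,2-dioxan-3-yl]acetate
Product: 29 2-[(3R,4S,6R)-4,6-dimethyl-6-[(2R,4E,6E)-2,4,6-trimethyl-8-phenylocta-4,6-dien-1-yl]-1,2-dioxan-3-yl]acetic acid, via lithium carboxylate 28 (not isolated)
Conditions: LiOH (3 equiv), THF/H2O, 0 °C → rt; then 1 M HCl to pH 3, 0 °C
Reagents that add atoms: lithium hydroxide, [Li+].[OH-]
Why: Saponification of the methyl ester by LiOH and cold acidification should give the acid, since a monocyclic dialkyl peroxide of this type tolerates brief exposure to cold aqueous hydroxide and no stereocentre carries an acidic hydrogen.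

**Compound list**

1 | (R)-4-benzyl-1,3-oxazolidin-2-one | O=C1N[C@H](Cc2ccccc2)CO1 | starting material
2 | propanoyl chloride | CCC(=O)Cl | starting material
3 | N-lithio derivative of 1 (not isolated) | [Li+].O=C1[N-][C@H](Cc2ccccc2)CO1 | intermediate
4 | (R)-4-benzyl-3-propanoyl-1,3-oxazolidin-2-one | CCC(=O)N1[C@H](Cc2ccccc2)COC1=O | intermediate
5 | 3-chloro-2-(chloromethyl)prop-1-ene | C=C(CCl)CCl | starting material
6 | 3-iodo-2-(iodomethyl)prop-1-ene | C=C(CI)CI | intermediate
7 | sodium Z-enolate of 4 (not isolated) | C/C=C(\[O-])N1[C@H](Cc2ccccc2)COC1=O.[Na+] | intermediate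
8 | (4R)-4-benzyl-3-[(2S)-4-(iodomethyl)-2-methylpent-4-enoyl]-1,3-oxazolidin-2-one (not isolated) | O=C1OC[C@@H](Cc2ccccc2)N1C(=O)[C@@H](C)CC(=C)CI | intermediate
9 | (4R,4'R)-3,3'-[(2S,6S)-2,6-dimethyl-4-methylideneheptanedioyl]bis(4-benzyl-1,3-oxazolidin-2-one) | O=C1OC[C@@H](Cc2ccccc2)N1C(=O)[C@@H](C)CC(=C)C[C@H](C)C(=O)N1[C@H](Cc2ccccc2)COC1=O | intermediate
10 | (4R)-4-benzyl-3-[(2S,6S)-7-hydroxy-2,6-dimethyl-4-methylideneheptanoyl]-1,3-oxazolidin-2-one (not isolated) | O=C1OC[C@@H](Cc2ccccc2)N1C(=O)[C@@H](C)CC(=C)C[C@H](C)CO | intermediate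
11 | (2S,6S)-2,6-dimethyl-4-methylideneheptane-1,7-diol | OC[C@@H](C)CC(=C)C[C@H](C)CO | intermediate
12 | monosodium alkoxide of 11 (not isolated) | [Na+].[O-]C[C@@H](C)CC(=C)C[C@H](C)CO | intermediate
13 | (2S,6S)-7-{[tert-butyl(dimethyl)silyl]oxy}-2,6-dimethyl-4-methylideneheptan-1-ol | CC(C)(C)[Si](C)(C)OC[C@@H](C)CC(=C)C[C@H](C)CO | intermediate
14 | tert-butyl{[(2S,6S)-7-iodo-2,6-dimethyl-4-methylideneheptyl]oxy}dimethylsilane | CC(C)(C)[Si](C)(C)OC[C@@H](C)CC(=C)C[C@H](C)CI | intermediate
15 | tert-butyl{[(2S,6S)-2,6-dimethyl-4-methylidenenon-8-yn-1-yl]oxy}dimethylsilane | CC(C)(C)[Si](C)(C)OC[C@@H](C)CC(=C)C[C@H](C)CC#C | intermediate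
16 | (E)-alkenyldimethylalane from 15 (not isolated) | CC(C)(C)[Si](C)(C)OC[C@@H](C)CC(=C)C[C@H](C)C/C(C)=C/[Al](C)C | intermediate
17 | tert-butyl{[(2S,6S,8E)-9-iodo-2,6,8-trimethyl-4-methylidenenon-8-en-1-yl]oxy}dimethylsilane | CC(C)(C)[Si](C)(C)OC[C@@H](C)CC(=C)C[C@H](C)C/C(C)=C/I | intermediate
18 | (2S,6S,8E)-9-iodo-2,6,8-trimethyl-4-methylidenenon-8-en-1-ol | OC[C@@H](C)CC(=C)C[C@H](C)C/C(C)=C/I | intermediate
19 | (2S,6S,8E)-9-iodo-2,6,8-trimethyl-4-methylidenenon-8-enal | O=C[C@@H](C)CC(=C)C[C@H](C)C/C(C)=C/I | intermediate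
20 | methyl (2E,4S,8S,10E)-11-iodo-4,8,10-trimethyl-6-methylideneundeca-2,10-dienoate | COC(=O)/C=C/[C@@H](C)CC(=C)C[C@H](C)C/C(C)=C/I | intermediate
21 | methyl (2E,4S,8R,10E)-11-iodo-4,6,8,10-tetramethyl-6-[(triethylsilyl)peroxy]undeca-2,10-dienoate, both C6 epimers | COC(=O)/C=C/[C@@H](C)CC(C)(OO[Si](CC)(CC)CC)C[C@H](C)C/C(C)=C/I | intermediate
22 | methyl (2E,4S,8R,10E)-6-hydroperoxy-11-iodo-4,6,8,10-tetramethylundeca-2,10-dienoate, both C6 epimers (not isolated) | COC(=O)/C=C/[C@@H](C)CC(C)(OO)C[C@H](C)C/C(C)=C/I | intermediate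
23 | methyl 2-[(3R,4S,6R)-6-[(2R,4E)-5-iodo-2,4-dimethylpent-4-en-1-yl]-4,6-dimethyl-1,2-dioxan-3-yl]acetate | I/C=C(\C)C[C@@H](C)C[C@]1(C)C[C@H](C)[C@@H](CC(=O)OC)OO1 | intermediate
24 | allylbenzene | C=CCc1ccccc1 | starting material
25 | 4,4,5,5-tetramethyl-2-(prop-1-en-2-yl)-1,3,2-dioxaborolane | CC(=C)B1OC(C)(C)C(C)(C)O1 | starting material
26 | 4,4,5,5-tetramethyl-2-[(2Z)-4-phenylbut-2-en-2-yl]-1,3,2-dioxaborolane | C/C(B1OC(C)(C)C(C)(C)O1)=C\Cc1ccccc1 | intermediate
27 | methyl 2-[(3R,4S,6R)-4,6-dimethyl-6-[(2R,4E,6E)-2,4,6-trimethyl-8-phenylocta-4,6-dien-1-yl]-1,2-dioxan-3-yl]acetate | CC(=C\Cc1ccccc1)/C=C(\C)C[C@@H](C)C[C@]1(C)C[C@H](C)[C@@H](CC(=O)OC)OO1 | intermediate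
28 | lithium carboxylate of 29 (not isolated) | CC(=C\Cc1ccccc1)/C=C(\C)C[C@@H](C)C[C@]1(C)C[C@H](C)[C@@H](CC(=O)[O-])OO1.[Li+] | intermediate
29 | 2-[(3R,4S,6R)-4,6-dimethyl-6-[(2R,4E,6E)-2,4,6-trimethyl-8-phenylocta-4,6-dien-1-yl]-1,2-dioxan-3-yl]acetic acid | CC(=C\Cc1ccccc1)/C=C(\C)C[C@@H](C)C[C@]1(C)C[C@H](C)[C@@H](CC(=O)O)OO1 | target

**Step count**

Total step count: 16. Longest linear sequence: 14 steps (steps 1, 3–13, 15 and 16); steps 2 and 14 are side branches.

**Steps most likely to fail**

Step 12 (hydroperoxysilylation). Hydrogen-atom transfer may not stay at the C6 methylidene group: transfer to the iodoalkene followed by loss of iodine, transfer to the enoate, or reduction of the peroxide by excess silane would all lower the yield. The fallback replaces the radical process by ionic Markovnikov chemistry; like step 12 it gives both C6 epimers. It sets out from enoate 20: one equivalent of HBr in CH2Cl2 at −78 °C should add to the most basic alkene and give methyl (2E,4S,8R,10E)-6-bromo-11-iodo-4,6,8,10-tetramethylundeca-2,10-dienoate F1. Silver-assisted substitution of the tertiary bromide (AgO2CCF3, anhydrous H2O2 in Et2O, 0 °C) should then give hydroperoxide 22, where the route is rejoined for the amine-catalysed ring closure of step 13.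

Step 13 (oxa-Michael ring closure). The addition may give poor trans/cis control at C3, may not go to completion because it is reversible, or the base may open the peroxide by abstraction of the C3 hydrogen (Kornblum–DeLaMare type fragmentation).

Step 15 (cross-coupling next to the peroxide). Zerovalent palladium may insert into the O–O bond, the aqueous base may open the β-peroxy ester by retro-oxa-Michael reaction, and slow transmetalation of the hindered boronate would favour both. The fallback avoids palladium and base. It sets out from boronate 26: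
- NaOH/I2 should give, with retention, [(2E)-3-iodobut-2-en-1-yl]benzene F2;
- iodine–lithium exchange (t-BuLi, Et2O, −78 °C) gives [(2Z)-4-phenylbut-2-en-2-yl]lithium F3;
- quenching with Bu3SnCl gives tributyl[(2E)-4-phenylbut-2-en-2-yl]stannane F4;
- Stille-type coupling of this stannane with iodoalkene 23, mediated by copper thiophene-2-carboxylate (monovalent copper) in N-methylpyrrolidone at 0 °C, should give ester 27, where the route is rejoined.

**Further compounds**

F1 | step 12 | methyl (2E,4S,8R,10E)-6-bromo-11-iodo-4,6,8,10-tetramethylundeca-2,10-dienoate (both C6 epimers) | COC(=O)/C=C/[C@@H](C)CC(C)(Br)C[C@H](C)C/C(C)=C/I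
F2 | step 15 | [(2E)-3-iodobut-2-en-1-yl]benzene | C/C(I)=C\Cc1ccccc1
F3 | step 15 | [(2Z)-4-phenylbut-2-en-2-yl]lithium | [Li]/C(C)=C/Cc1ccccc1
F4 | step 15 | tributyl[(2E)-4-phenylbut-2-en-2-yl]stannane | CCCC[Sn](CCCC)(CCCC)/C(C)=C/Cc1ccccc1
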